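**Strategy.** The depside is cut inside ring A and not at the ester: ring A C6, C1, C2 and C3 come from C6, C5, C4 and C3 of a 2-pyrone that already carries the ring B aryl ester on C5, and C4/C5 come from a silyl ynol ether. The step exploits the 2,4-dioxygenation of ring A with hydrogen on C3 and C5. One inverse-demand Diels–Alder reaction followed by loss of CO2 forms the C3–C4 and C5–C6 bonds and delivers the fully substituted, already acylated benzene ring with both phenols differentiated. The precursor is the ring B ester of 4-benzyloxy-6-propyl-2-pyrone-5-carboxylic acid, assembled from a β-keto ester and malonyl dichloride.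

Key step: step 11

Remarks:
- The target has no stereocentre, so no configuration has to be set.
- Ring A is numbered from the carboxyl-bearing carbon C1 to the propyl-bearing carbon C6; its silyloxy carbon C4 lies meta to the benzyloxy carbon C2 and para to C1. The pyrone is numbered O1, C2 (lactone carbonyl) to C6 (propyl-bearing).
- 3-Phenylisoxazole is taken as a purchasable heterocycle.

**Step 1**
Reactants: 1 5-propylresorcinol
Product: 3 2,4-dihydroxy-6-propylbenzaldehyde, via (2,4-dihydroxy-6-propylbenzylidene)dimethyliminium chloride 2 (not isolated)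
Conditions: POCl3, DMF, MeCN, 0 °C → rt; then H2O, 50 °C
Reagents that add atoms: N,N-dimethylformamide, CN(C)C=O; water, O
Why: Vilsmeier–Haack formylation of a 5-alkylresorcinol should take place at the ring carbon ortho to one hydroxyl and para to the other, as it does for orcinol, and the iminium salt is hydrolysed on aqueous work-up.

**Step 2**
Reactants: 3 2,4-dihydroxy-6-propylbenzaldehyde
Product: 4 4-(benzyloxy)-2-hydroxy-6-propylbenzaldehyde
Conditions: BnBr (1.05 equiv), NaHCO3, KI (cat.), MeCN, 80 °C
Reagents that add atoms: benzyl bromide, BrCc1ccccc1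
Why: Williamson etherification with a weak base should be selective for the 4-hydroxyl, because the 2-hydroxyl is held in a hydrogen bond to the formyl group and is less acidic and less nucleophilic.

**Step 3**
Reactants: 4 4-(benzyloxy)-2-hydroxy-6-propylbenzaldehyde
Product: 5 4-(benzyloxy)-2-hydroxy-6-propylbenzoic acid
Conditions: NaClO2, NaH2PO4, 2-methylbut-2-ene (excess), t-BuOH/THF/H2O, 0 °C → rt
Reagents that add atoms: sodium chlorite, [Na+].[O-]Cl=O
Why: Pinnick (Lindgren) chlorite oxidation converts hindered phenolic benzaldehydes into the acids under buffered conditions, and the alkene scavenger intercepts HOCl before it can chlorinate the electron-rich ring.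

**Step 4**
Reactants: 5 4-(benzyloxy)-2-hydroxy-6-propylbenzoic acid
Product: 6 methyl 4-(benzyloxy)-2-methoxy-6-propylbenzoate
Conditions: MeI (3 equiv), K2CO3, DMF, 50 °C
Reagents that add atoms: iodomethane, CI
Why: Exhaustive SN2 methylation with carbonate in DMF should alkylate both the carboxylate and the salicylate-type phenol, while the benzyl ether is inert.

**Step 5**
Reactants: 6 methyl 4-(benzyloxy)-2-methoxy-6-propylbenzoate
Product: 7 methyl 4-hydroxy-2-methoxy-6-propylbenzoate (ring B phenol)
Conditions: H2 (1 atm), Pd/C (10%), EtOAc, rt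
Reagents that add atoms: none
Why: Hydrogenolysis of the aryl benzyl ether over palladium should free the 4-hydroxyl without touching the methyl ester or the methyl ether.

**Step 6**
Reactants: 8 Meldrum's acid (2,2-dimethyl-1,3-dioxane-4,6-dione), 9 butyryl chloride
Product: 10 5-(1-hydroxybutylidene)-2,2-dimethyl-1,3-dioxane-4,6-dione (butyryl Meldrum's acid, enol form)
Conditions: pyridine (2 equiv), CH2Cl2, 0 °C → rt
Reagents that add atoms: none
Why: C-acylation of Meldrum's acid with an acid chloride and pyridine (Oikawa–Yonemitsu procedure) reliably gives the enolised acyl Meldrum's acid.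

**Step 7**
Reactants: 10 butyryl Meldrum's acid, 7 methyl 4-hydroxy-2-methoxy-6-propylbenzoate
Product: 12 3-methoxy-4-(methoxycarbonyl)-5-propylphenyl 3-oxohexanoate, via butyrylketene 11 (not isolated)
Conditions: PhMe, 110 °C
Reagents that add atoms: none
Why: Thermolysis of the acyl Meldrum's acid expels acetone and CO2 to give the acylketene, which the phenol should trap as the aryl β-keto ester under neutral conditions.

**Step 8**
Reactants: 12 3-methoxy-4-(methoxycarbonyl)-5-propylphenyl 3-oxohexanoate, 13 malonyl dichloride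
Product: 15 3-methoxy-4-(methoxycarbonyl)-5-propylphenyl 4-hydroxy-2-oxo-6-propyl-2H-pyran-5-carboxylate, via C-acylated malonyl monochloride 14 (not isolated)
Conditions: 13 (1.1 equiv), ClCH2CH2Cl, rt → 70 °C, N2 sweep
Reagents that add atoms: none
Why: Malonyl dichloride acts as a 1,3-bis-electrophile toward β-keto esters, C-acylation at the active methylene followed by lactonisation of the ketone enol onto the second acid chloride giving the 4-hydroxy-2-pyrone-5-carboxylate with the propyl ketone carbon as C6.

**Step 9**
Reactants: 15 3-methoxy-4-(methoxycarbonyl)-5-propylphenyl 4-hydroxy-2-oxo-6-propyl-2H-pyran-5-carboxylate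
Product: 16 3-methoxy-4-(methoxycarbonyl)-5-propylphenyl 4-(benzyloxy)-2-oxo-6-propyl-2H-pyran-5-carboxylate
Conditions: BnOH, PPh3, DIAD, THF, 0 °C → rt
Reagents that add atoms: benzyl alcohol, OCc1ccccc1
Why: Mitsunobu etherification uses the acidic 4-hydroxyl (a vinylogous carboxylic acid) as pronucleophile and alkylates 4-hydroxy-2-pyrones on O4, which avoids the 2-alkoxy-4-pyrone and C3-benzyl products that metal-salt alkylations with benzyl halides can give.

**Step 10**
Reactants: 17 3-phenylisoxazole
Product: 20 (triisopropylsilyloxy)ethyne, via 5-lithio-3-phenylisoxazole 18 (not isolated), via lithium ethynolate 19 (not isolated)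
Conditions: n-BuLi (1.0 equiv), THF, −78 → −30 °C; then i-Pr3SiCl, −78 °C → rt
Reagents that add atoms: chlorotriisopropylsilane, CC(C)[Si](Cl)(C(C)C)C(C)C
Why: Deprotonation of a 3-substituted isoxazole at C5 triggers the cycloreversion to a nitrile and a lithium ynolate (Schöllkopf–Hoppe ynolate generation), and the ynolate should be O-silylated by the bulky chlorosilane as in the Kowalski synthesis of ynol silyl ethers, the triisopropylsilyl group slowing the silyl shift to the silylketene.

**Step 11**
Reactants: 16 3-methoxy-4-(methoxycarbonyl)-5-propylphenyl 4-(benzyloxy)-2-oxo-6-propyl-2H-pyran-5-carboxylate, 20 (triisopropylsilyloxy)ethyne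
Product: 22 3-methoxy-4-(methoxycarbonyl)-5-propylphenyl 2-(benzyloxy)-6-propyl-4-[(triisopropylsilyl)oxy]benzoate, via 2-oxabicyclo[2.2.2]octa-5,7-dien-3-one cycloadduct 21 (not isolated)
Conditions: 20 (3 equiv), PhMe, 105 °C, sealed tube
Reagents that add atoms: none
Why: The electron-poor diene C3=C4–C5=C6 of pyrone 16 and the electron-rich ynol ether 20 should combine in an asynchronous inverse-electron-demand (4+2) cycloaddition in which the alkyne CH carbon bonds to pyrone C6 and the silyloxy-bearing carbon to C3, and the bridged lactone 21 then expels CO2 by cycloreversion to give the benzene ring without a separate oxidation. The closest known reactions are the benzannulations of 2-pyrone-5-carboxylates with ynamines, alkoxyalkynes and ketene acetals, and the metal-promoted benzannulation of siloxyalkynes with 2-pyrones. Ring A is closed by an intermolecular (4+2) cycloaddition that forms its C3–C4 and C5–C6 bonds in one operation, and the retro-(4+2) loss of the CO2 bridge makes the sequence irreversible. No stereocentre remains, since the two bridgehead stereocentres of 21 become sp2 carbons of the arene. The step needs regioselectivity, which matched polarity should secure: C6 is the β-carbon of the 5-ester and the δ-carbon of the lactone carbonyl and therefore electrophilic, C3 is the electron-rich β-carbon of the 4-benzyloxy enol ether, and the ynol ether is nucleophilic at its CH terminus, which is also the smaller end and so the one able to approach the fully substituted C6. Excess 20 compensates for its slow thermal isomerisation to the silylketene.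

**Step 12**
Reactants: 22 3-methoxy-4-(methoxycarbonyl)-5-propylphenyl 2-(benzyloxy)-6-propyl-4-[(triisopropylsilyl)oxy]benzoate
Product: 23 3-methoxy-4-(methoxycarbonyl)-5-propylphenyl 2-(benzyloxy)-4-hydroxy-6-propylbenzoate
Conditions: Bu4NF (1.1 equiv), AcOH (1.2 equiv), THF, 0 °C
Reagents that add atoms: none
Why: Fluoride cleaves the aryl silyl ether through a pentacoordinate silicate, and acetic acid buffers the phenoxide so that the two aryl esters should not be attacked.

**Step 13**
Reactants: 23 3-methoxy-4-(methoxycarbonyl)-5-propylphenyl 2-(benzyloxy)-4-hydroxy-6-propylbenzoate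
Product: 24 3-methoxy-4-(methoxycarbonyl)-5-propylphenyl 2,4-dihydroxy-6-propylbenzoate (CNP0177078.0)
Conditions: H2 (1 atm), Pd/C (10%), EtOAc, rt
Reagents that add atoms: none
Why: Catalytic hydrogenolysis should remove the remaining benzyl ether under neutral conditions that leave the depside ester, the methyl ester and the methyl ether intact.

**Compound list**

1 | 5-propylresorcinol (5-propylbenzene-1,3-diol) | CCCc1cc(O)cc(O)c1 | starting material
2 | (2,4-dihydroxy-6-propylbenzylidene)dimethyliminium chloride | CCCc1cc(O)cc(O)c1C=[N+](C)C.[Cl-] | intermediate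
3 | 2,4-dihydroxy-6-propylbenzaldehyde | CCCc1cc(O)cc(O)c1C=O | intermediate
4 | 4-(benzyloxy)-2-hydroxy-6-propylbenzaldehyde | CCCc1cc(OCc2ccccc2)cc(O)c1C=O | intermediate
5 | 4-(benzyloxy)-2-hydroxy-6-propylbenzoic acid | CCCc1cc(OCc2ccccc2)cc(O)c1C(=O)O | intermediate
6 | methyl 4-(benzyloxy)-2-methoxy-6-propylbenzoate | CCCc1cc(OCc2ccccc2)cc(OC)c1C(=O)OC | intermediate
7 | methyl 4-hydroxy-2-methoxy-6-propylbenzoate (ring B phenol) | CCCc1cc(O)cc(OC)c1C(=O)OC | intermediate
8 | Meldrum's acid (2,2-dimethyl-1,3-dioxane-4,6-dione) | CC1(C)OC(=O)CC(=O)O1 | starting material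
9 | butyryl chloride | CCCC(=O)Cl | starting material
10 | 5-(1-hydroxybutylidene)-2,2-dimethyl-1,3-dioxane-4,6-dione | CCCC(O)=C1C(=O)OC(C)(C)OC1=O | intermediate
11 | butyrylketene (3-oxohex-1-en-1-one) | CCCC(=O)C=C=O | intermediate
12 | 3-methoxy-4-(methoxycarbonyl)-5-propylphenyl 3-oxohexanoate | CCCC(=O)CC(=O)Oc1cc(CCC)c(C(=O)OC)c(OC)c1 | intermediate
13 | malonyl dichloride | O=C(Cl)CC(=O)Cl | starting material
14 | 3-methoxy-4-(methoxycarbonyl)-5-propylphenyl 2-(3-chloro-3-oxopropanoyl)-3-oxohexanoate (racemic, enolisable) | CCCC(=O)C(C(=O)CC(=O)Cl)C(=O)Oc1cc(CCC)c(C(=O)OC)c(OC)c1 | intermediate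
15 | 3-methoxy-4-(methoxycarbonyl)-5-propylphenyl 4-hydroxy-2-oxo-6-propyl-2H-pyran-5-carboxylate | CCCC1=C(C(=O)Oc2cc(CCC)c(C(=O)OC)c(OC)c2)C(O)=CC(=O)O1 | intermediate
16 | 3-methoxy-4-(methoxycarbonyl)-5-propylphenyl 4-(benzyloxy)-2-oxo-6-propyl-2H-pyran-5-carboxylate | CCCC1=C(C(=O)Oc2cc(CCC)c(C(=O)OC)c(OC)c2)C(OCc2ccccc2)=CC(=O)O1 | intermediate
17 | 3-phenylisoxazole | c1ccc(cc1)-c1ccon1 | starting material
18 | 5-lithio-3-phenylisoxazole | [Li]c1cc(-c2ccccc2)no1 | intermediate
19 | lithium ethynolate | [Li+].[O-]C#C | intermediate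
20 | (triisopropylsilyloxy)ethyne | C#CO[Si](C(C)C)(C(C)C)C(C)C | intermediate
21 | 3-methoxy-4-(methoxycarbonyl)-5-propylphenyl 5-(benzyloxy)-3-oxo-1-propyl-8-[(triisopropylsilyl)oxy]-2-oxabicyclo[2.2.2]octa-5,7-diene-6-carboxylate (racemic) | CCCC12OC(=O)C(C(OCc3ccccc3)=C1C(=O)Oc4cc(CCC)c(C(=O)OC)c(OC)c4)C(O[Si](C(C)C)(C(C)C)C(C)C)=C2 | intermediate
22 | 3-methoxy-4-(methoxycarbonyl)-5-propylphenyl 2-(benzyloxy)-6-propyl-4-[(triisopropylsilyl)oxy]benzoate | CCCc1cc(O[Si](C(C)C)(C(C)C)C(C)C)cc(OCc2ccccc2)c1C(=O)Oc1cc(CCC)c(C(=O)OC)c(OC)c1 | intermediate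
23 | 3-methoxy-4-(methoxycarbonyl)-5-propylphenyl 2-(benzyloxy)-4-hydroxy-6-propylbenzoate | CCCc1cc(O)cc(OCc2ccccc2)c1C(=O)Oc1cc(CCC)c(C(=O)OC)c(OC)c1 | intermediate
24 | 3-methoxy-4-(methoxycarbonyl)-5-propylphenyl 2,4-dihydroxy-6-propylbenzoate (CNP0177078.0) | CCCc1cc(O)cc(O)c1C(=O)Oc1cc(CCC)c(C(=O)OC)c(OC)c1 | target

**Totals.** Total step count: 13. Longest linear sequence: 11 steps (steps 1–5, 7–9, 11–13).

**Steps most likely to fail**

Step 11. The cycloaddition may be slower than the thermal decay of ynol ether 20 (silyl shift to the silylketene, then ketene–alkyne oligomerisation), so that the benzyloxy-deactivated pyrone is recovered or adds with poor orientation control. The fallback builds ring A from aldehyde 3 and joins it to phenol 7 by a classical depside esterification, returning to the route at 22. Selective silylation of the 4-hydroxyl of 3 (i-Pr3SiCl, imidazole, CH2Cl2) would give 2-hydroxy-6-propyl-4-[(triisopropylsilyl)oxy]benzaldehyde F1. Mitsunobu benzylation of the remaining hydroxyl (BnOH, PPh3, DIAD) would give 2-(benzyloxy)-6-propyl-4-[(triisopropylsilyl)oxy]benzaldehyde F2. Pinnick oxidation (NaClO2, NaH2PO4, 2-methylbut-2-ene) would give 2-(benzyloxy)-6-propyl-4-[(triisopropylsilyl)oxy]benzoic acid F3. Its mixed anhydride with (CF3CO)2O in toluene should acylate 7 to give 22, after which steps 12 and 13 follow unchanged.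

Step 10. Lithiation and fragmentation may not be clean (n-BuLi adding to the benzonitrile that is released or to the ring N–O bond), and the unhindered ynolate may be silylated on carbon, leading to the silylketene. The fallback replaces the alkyne by a ketene acetal, setting out from pyrone 16 and returning at 24. Bromoacetaldehyde diethyl acetal would be transacetalised with benzyl alcohol (TsOH cat., removal of ethanol) to 2-bromo-1,1-bis(benzyloxy)ethane F4. KOt-Bu in THF would eliminate HBr to give 1,1-bis(benzyloxy)ethene F5. Its inverse-demand Diels–Alder reaction with 16 (PhMe, 80–110 °C), followed by loss of CO2 and of benzyl alcohol, should give 3-methoxy-4-(methoxycarbonyl)-5-propylphenyl 2,4-bis(benzyloxy)-6-propylbenzoate F6. Hydrogenolysis of F6 (H2, Pd/C) leads directly to 24.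

Step 8. Under the hydrogen chloride released, the electron-rich aryl β-keto ester may undergo Pechmann-type ring closure onto ring B or ester cleavage faster than C-acylation by malonyl dichloride. The fallback builds the pyrone on an allyl ester and attaches ring B last, setting out from 10 and returning at 16. Thermolysis of 10 with allyl alcohol would give allyl 3-oxohexanoate F7. Malonyl dichloride 13 would close allyl 4-hydroxy-2-oxo-6-propyl-2H-pyran-5-carboxylate F8, on the simple alkyl β-keto ester class for which this annulation is established. Mitsunobu benzylation would give allyl 4-(benzyloxy)-2-oxo-6-propyl-2H-pyran-5-carboxylate F9. Pd(PPh3)4 (zerovalent palladium) with PhSiH3 would remove the allyl group to give 4-(benzyloxy)-2-oxo-6-propyl-2H-pyran-5-carboxylic acid F10. Oxalyl chloride with catalytic DMF would give 4-(benzyloxy)-2-oxo-6-propyl-2H-pyran-5-carbonyl chloride F11, which should acylate phenol 7 (Et3N, DMAP, CH2Cl2) to 16.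

**Further compounds**

F1 | step 11 | 2-hydroxy-6-propyl-4-[(triisopropylsilyl)oxy]benzaldehyde | CCCc1cc(O[Si](C(C)C)(C(C)C)C(C)C)cc(O)c1C=O
F2 | step 11 | 2-(benzyloxy)-6-propyl-4-[(triisopropylsilyl)oxy]benzaldehyde | CCCc1cc(O[Si](C(C)C)(C(C)C)C(C)C)cc(OCc2ccccc2)c1C=O
F3 | step 11 | 2-(benzyloxy)-6-propyl-4-[(triisopropylsilyl)oxy]benzoic acid | CCCc1cc(O[Si](C(C)C)(C(C)C)C(C)C)cc(OCc2ccccc2)c1C(=O)O
F4 | step 10 | 2-bromo-1,1-bis(benzyloxy)ethane | BrCC(OCc1ccccc1)OCc1ccccc1
F5 | step 10 | 1,1-bis(benzyloxy)ethene | C=C(OCc1ccccc1)OCc1ccccc1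
F6 | step 10 | 3-methoxy-4-(methoxycarbonyl)-5-propylphenyl 2,4-bis(benzyloxy)-6-propylbenzoate | CCCc1cc(OCc2ccccc2)cc(OCc2ccccc2)c1C(=O)Oc1cc(CCC)c(C(=O)OC)c(OC)c1
F7 | step 8 | allyl 3-oxohexanoate | CCCC(=O)CC(=O)OCC=C
F8 | step 8 | allyl 4-hydroxy-2-oxo-6-propyl-2H-pyran-5-carboxylate | CCCC1=C(C(=O)OCC=C)C(O)=CC(=O)O1
F9 | step 8 | allyl 4-(benzyloxy)-2-oxo-6-propyl-2H-pyran-5-carboxylate | CCCC1=C(C(=O)OCC=C)C(OCc2ccccc2)=CC(=O)O1
F10 | step 8 | 4-(benzyloxy)-2-oxo-6-propyl-2H-pyran-5-carboxylic acid | CCCC1=C(C(=O)O)C(OCc2ccccc2)=CC(=O)O1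
F11 | step 8 | 4-(benzyloxy)-2-oxo-6-propyl-2H-pyran-5-carbonyl chloride | CCCC1=C(C(=O)Cl)C(OCc2ccccc2)=CC(=O)O1
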